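**Retrosynthetic overview**

1. Locants used as names: ring A (pyrroline) N4–C3–C2–C1–C9a; ring B (azepine) N4, C5–C8, C9, C9a; ring C (cyclohexene) C9a, C9, C10 (ethyl), C11 (OH), C12, C1; ring D (γ-lactone) O1–C14(=O)–C13(CH3)–C12–C1; ring E (side lactone) C18–C21 on C3.
2. Late disconnections: ring B by double alkylation (N4–C5, C8–C9) of a cyclic imine with 1,4-diiodobutane; ring A by condensation of a C3 amine with a C9a ketone; ring E and the C3/C18 pair by a sulfinimine vinylogous Mannich reaction; the C13 and C20 methyl centres by one hydrogenation.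
3. Key disconnection: ring D is cut at O1–C1 and C13–C14, so that CO2 is stitched between a C13 vinyllithium (Shapiro) and a C1–C9a epoxide on ring C.
4. Enabling feature: C1 is a tertiary C–O carbon vicinal to C9a (the future enamine carbon) and 1,3 to C13 through C12, and O1, C13 and O11 all sit on one face of ring C; a C1–C9a epoxide anti to the C12 arm therefore gives the tertiary C–O bond, its configuration and the C9a oxygen in one event.
5. Ring C comes from ring-closing metathesis of an Evans syn-aldol adduct (C11–C12 bond) of (R)-2-ethylpent-4-enal and an isoprenol-derived imide; ring order C, then D (key), E, A, B.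

Key step: step 14

Remark: starting materials 1, 2, 4, 8, 9, 12, 20, 26, 28 and 34 are taken as commercially available; the locants above are used only as names in the text.

**Step 1**
Reactants: 1 (4S)-4-benzyl-1,3-oxazolidin-2-one; 2 butanoyl chloride
Product: 3 (4S)-4-benzyl-3-butanoyl-1,3-oxazolidin-2-one
Conditions: n-BuLi, THF, −78 °C; then 2, −78 to 0 °C
Reagents that add atoms: none
Why: N-acylation of the lithiated oxazolidinone by the acid chloride (standard loading of an Evans auxiliary); no stereocentre is formed.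

**Step 2**
Reactants: 3; 4 allyl bromide
Product: 5 (4S)-4-benzyl-3-[(2R)-2-ethylpent-4-enoyl]-1,3-oxazolidin-2-one
Conditions: NaN(SiMe3)2, THF, −78 °C; then 4, −78 to −40 °C
Reagents that add atoms: none
Why: Evans asymmetric alkylation, in which the chelated Z-sodium enolate is allylated on the face opposite the benzyl group, setting the future C10 centre as (R).

**Step 3**
Reactants: 5
Product: 6 (2R)-2-ethylpent-4-en-1-ol
Conditions: LiBH4, MeOH (1 equiv), Et2O, 0 °C
Reagents that add atoms: none
Why: reductive cleavage of the imide at the exocyclic carbonyl releases the primary alcohol and the auxiliary without touching the stereocentre.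

**Step 4**
Reactants: 6
Product: 7 (2R)-2-ethylpent-4-enal
Conditions: Dess–Martin periodinane, NaHCO3, CH2Cl2, 0 °C to rt; used at once as a solution
Reagents that add atoms: none
Why: Dess–Martin oxidation under buffered, non-basic conditions should give the α-branched aldehyde without racemisation.

**Step 5**
Reactants: 8 3-methylbut-3-en-1-ol; 9 carbon dioxide
Product: 11 3-methylidene-5-(triethylsilyloxy)pentanoic acid, via bis-silylated hydroxy acid 10 (not isolated)
Conditions: n-BuLi (2.2 equiv), TMEDA, Et2O–hexane, 0 °C to rt; CO2, −78 °C; Et3SiCl (2.2 equiv), −78 to 0 °C; then K2CO3 (cat.), MeOH–H2O, 0 °C; citric acid work-up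
Reagents that add atoms: chlorotriethylsilane CC[Si](Cl)(CC)CC
Why: allylic metalation of the homoallylic alkoxide gives a dianion whose symmetrical allyl anion is carboxylated by CO2; both lithium salts are silylated and the labile silyl ester is hydrolysed selectively.

**Step 6**
Reactants: 11; 12 (4R)-4-benzyl-1,3-oxazolidin-2-one
Product: 13 (4R)-4-benzyl-3-[3-methylidene-5-(triethylsilyloxy)pentanoyl]-1,3-oxazolidin-2-one
Conditions: pivaloyl chloride, Et3N, THF, −20 °C; then lithiated 12 (n-BuLi, THF, −78 °C), −78 to 0 °C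
Reagents that add atoms: none
Why: mixed pivalic anhydride acylation of the lithiated auxiliary, which attacks the less hindered carbonyl of the anhydride.

**Step 7**
Reactants: 13; 7
Product: 14 (4R)-4-benzyl-3-[(2R,3S,4R)-4-ethyl-3-hydroxy-2-[4-(triethylsilyloxy)but-1-en-2-yl]hept-6-enoyl]-1,3-oxazolidin-2-one
Conditions: Bu2BOTf, iPr2NEt, CH2Cl2, −78 to 0 °C; 7, −78 to 0 °C; then pH 7 buffer, MeOH, H2O2, 0 °C
Reagents that add atoms: none
Why: Evans syn-aldol reaction through the Z-boron enolate and a Zimmerman–Traxler transition state, in which the (R)-auxiliary sets C12 and C11 (2R,3S) and overrides the weak Felkin bias of aldehyde 7, whose two α-substituents are of similar size.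

**Step 8**
Reactants: 14
Product: 15 (2R,3S,4R)-4-ethyl-3-hydroxy-N-methoxy-N-methyl-2-[4-(triethylsilyloxy)but-1-en-2-yl]hept-6-enamide
Conditions: MeNHOMe·HCl, AlMe3, THF, 0 °C to rt; Rochelle salt work-up
Reagents that add atoms: N,O-dimethylhydroxylamine hydrochloride CNOC.Cl
Why: AlMe3-mediated Weinreb transamidation of the aldol imide, assisted by the free β-hydroxyl, removes the auxiliary without epimerising C12.

**Step 9**
Reactants: 15
Product: 16 (2R,3S,4R)-3-(tert-butyldimethylsilyloxy)-4-ethyl-N-methoxy-N-methyl-2-[4-(triethylsilyloxy)but-1-en-2-yl]hept-6-enamide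
Conditions: TBSOTf, 2,6-lutidine, CH2Cl2, −78 to 0 °C
Reagents that add atoms: tert-butyldimethylsilyl trifluoromethanesulfonate CC(C)(C)[Si](C)(C)OS(=O)(=O)C(F)(F)F
Why: silylation of the hindered secondary alcohol with the silyl triflate gives an ether that outlasts the primary triethylsilyl ether under acid.

**Step 10**
Reactants: 16
Product: 17 (1R,5R,6S)-6-(tert-butyldimethylsilyloxy)-5-ethyl-N-methoxy-N-methyl-2-[2-(triethylsilyloxy)ethyl]cyclohex-2-ene-1-carboxamide
Conditions: second-generation Grubbs catalyst (5 mol %), CH2Cl2, 40 °C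
Reagents that add atoms: none
Why: ring-closing metathesis of the 1,7-diene closes ring C as a trisubstituted cyclohexene, driven by loss of ethene.

**Step 11**
Reactants: 17
Product: 18 epoxy Weinreb amide (C1–C9a epoxide of 17 on the ring face opposite the carboxamide and silyloxy groups)
Conditions: mCPBA, NaHCO3, CH2Cl2, 0 °C
Reagents that add atoms: 3-chloroperbenzoic acid OOC(=O)c1cccc(Cl)c1
Why: Prilezhaev epoxidation of the electron-rich trisubstituted alkene, in which the peracid approaches anti to the adjacent C12 carboxamide arm and the C11 silyloxy group (both on the same face), sets C1 and C9a as the anti epoxide.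

**Step 12**
Reactants: 18
Product: 19 epoxy methyl ketone (C12 acetyl, epoxide as in 18)
Conditions: MeLi, THF, −78 °C; aq. NH4Cl
Reagents that add atoms: methyllithium [Li]C
Why: Weinreb ketone synthesis, in which the stable chelated tetrahedral intermediate prevents over-addition and the trisubstituted epoxide is inert to MeLi at −78 °C.

**Step 13**
Reactants: 19; 20 2,4,6-tri(propan-2-yl)benzenesulfonohydrazide
Product: 21 (E)-trisylhydrazone of 19
Conditions: THF, 4 Å molecular sieves, rt (no added acid)
Reagents that add atoms: none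
Why: condensation of the methyl ketone with the sulfonyl hydrazide gives the E-hydrazone, with the sulfonamide anti to the branched C12 side.

**Step 14**
Reactants: 21; 9 carbon dioxide
Product: 24 α-methylene lactone diol (ring D closed; cis-fused; C9a–OH trans to O1; primary alcohol free; C11–OTBS), via vinyllithium 22 (not isolated), via lithium acrylate 23 (not isolated)
Conditions: n-BuLi (2.2 equiv), THF–TMEDA, −78 °C then 0 °C (N2 evolution); CO2, −78 °C; then 1 M HCl, THF, 0 °C to rt
Reagents that add atoms: none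
Why: Shapiro reaction with CO2 trapping followed by acid-triggered epoxy-acid lactonisation, the closest known reaction type being the one-flask α-methylene-γ-butyrolactone synthesis from trisylhydrazone dianions: the E-hydrazone is deprotonated at N–H and at the syn methyl group, expels sulfinate and N2 at 0 °C to give vinyllithium 22, which adds to CO2 through C13 (new C13–C14 bond) to give carboxylate 23. On acidification the acrylic acid attacks the protonated C1–C9a epoxide at its tertiary carbon C1 (new O–C1 bond). Only ring D is closed, in a 5-exo-tet mode with backside (anti) opening. The new stereocentre C1 is set by the tether from C12: the carboxyl arm lies on the ring face opposite the epoxide oxygen, so inversion at C1 gives the cis-fused lactone with O1 syn to C13 and O11, while C9a keeps a trans hydroxyl that is oxidised later and C10–C12 are untouched. The step needs vinyl-anion formation on the methyl side (secured by the syn-directing E-hydrazone and the hindered tertiary C12–H), an epoxide that survives the organolithium stage (trisubstituted, no Lewis acid, −78 to 0 °C) and opening at C1 rather than C9a (5-exo over 6-endo, tertiary centre). The same aqueous acid removes the primary triethylsilyl group and leaves the secondary TBS ether.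

**Step 15**
Reactants: 24
Product: 25 keto aldehyde (C9a ketone, C3 aldehyde)
Conditions: Dess–Martin periodinane (3 equiv), NaHCO3, CH2Cl2, 0 °C to rt
Reagents that add atoms: none
Why: double Dess–Martin oxidation converts the secondary and primary alcohols together under non-basic conditions that should not trigger β-elimination of the lactone carboxylate.

**Step 16**
Reactants: 25; 26 (R)-2-methylpropane-2-sulfinamide
Product: 27 (R)-N-sulfinyl aldimine at C3 (E)
Conditions: anhydrous CuSO4, CH2Cl2, rt
Reagents that add atoms: none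
Why: Ellman condensation under neutral dehydrating conditions engages only the aldehyde, because the α-quaternary C9a ketone is too hindered to condense.

**Step 17**
Reactants: 28 3-methylfuran-2(5H)-one
Product: 29 triisopropyl[(3-methylfuran-2-yl)oxy]silane
Conditions: TIPSOTf, Et3N, CH2Cl2, 0 °C
Reagents that add atoms: triisopropylsilyl trifluoromethanesulfonate CC(C)[Si](OS(=O)(=O)C(F)(F)F)(C(C)C)C(C)C
Why: soft enolisation and O-silylation of the butenolide gives the aromatic 2-silyloxyfuran.

**Step 18**
Reactants: 27; 29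
Product: 30 threo butenolide sulfinamide (C3–C18 bond formed)
Conditions: TMSOTf (20 mol %), CH2Cl2, −78 °C; aq. NaHCO3
Reagents that add atoms: none
Why: vinylogous Mukaiyama–Mannich reaction through an open transition state, in which the furan C5 attacks the imine face opposite the tert-butyl group of the (R)-sulfinyl unit to set C3 as (S) and the threo preference of silyloxyfuran additions sets C18 as (S).

**Step 19**
Reactants: 30
Product: 31 bis-lactone keto sulfinamide (C13 and C20 methyl centres set)
Conditions: H2 (3 atm), Pd/C (10 %), EtOAc, rt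
Reagents that add atoms: none
Why: heterogeneous hydrogenation adds to the exocyclic methylene of ring D from its convex face (C13–H syn to C12–H) and to the butenolide from the face opposite the C18 substituent (cis lactone, C20), leaving the ketone and sulfinamide intact.

**Step 20**
Reactants: 31
Product: 33 cyclic imine (ring A closed as 1-pyrroline; C11–OTBS), via aminoketone hydrochloride 32 (not isolated)
Conditions: HCl (4 M in dioxane, 2 equiv), MeOH, 0 °C, 30 min; then Et3N, 4 Å molecular sieves, CH2Cl2, rt
Reagents that add atoms: none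
Why: acidolysis of the N–S bond frees the C3 amine, which condenses intramolecularly with the C9a ketone (5-membered ring formation) faster than it attacks either lactone, with no change at C3.

**Step 21**
Reactants: 33; 34 1,4-diiodobutane
Product: 36 O-TBS-protected target, via N-(4-iodobutyl)enamine 35 (not isolated)
Conditions: iPr2NEt (3 equiv), MeCN, 60 °C
Reagents that add atoms: none
Why: annulation of a cyclic imine with a 1,4-dihalide: N-alkylation gives an iminium that can lose a proton only at C9 (C1 is quaternary), and the resulting enamine closes ring B by 7-(enolendo)-exo-tet C-alkylation and a second deprotonation to the tetrasubstituted C9=C9a enamine.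

**Step 22**
Reactants: 36
Product: 37 target (CNP0154902.1)
Conditions: HF·pyridine, pyridine, THF, 0 °C to rt; aq. NaHCO3
Reagents that add atoms: none
Why: buffered fluoride desilylation frees the C11 hydroxyl last and under conditions too mild for acyl migration of ring D from O1 to O11.

**Compound list**

1 | (4S)-4-benzyl-1,3-oxazolidin-2-one | O=C1N[C@@H](Cc2ccccc2)CO1 | starting material
2 | butanoyl chloride | CCCC(Cl)=O | starting material
3 | (4S)-4-benzyl-3-butanoyl-1,3-oxazolidin-2-one | CCCC(=O)N1[C@@H](Cc2ccccc2)COC1=O | intermediate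
4 | allyl bromide | C=CCBr | starting material
5 | (4S)-4-benzyl-3-[(2R)-2-ethylpent-4-enoyl]-1,3-oxazolidin-2-one | CC[C@H](CC=C)C(=O)N1[C@@H](Cc2ccccc2)COC1=O | intermediate
6 | (2R)-2-ethylpent-4-en-1-ol | CC[C@@H](CO)CC=C | intermediate
7 | (2R)-2-ethylpent-4-enal | CC[C@@H](C=O)CC=C | intermediate
8 | 3-methylbut-3-en-1-ol | CC(=C)CCO | starting material
9 | carbon dioxide | O=C=O | starting material
10 | triethylsilyl 3-methylidene-5-(triethylsilyloxy)pentanoate | C=C(CCO[Si](CC)(CC)CC)CC(=O)O[Si](CC)(CC)CC | intermediate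
11 | 3-methylidene-5-(triethylsilyloxy)pentanoic acid | C=C(CCO[Si](CC)(CC)CC)CC(O)=O | intermediate
12 | (4R)-4-benzyl-1,3-oxazolidin-2-one | O=C1N[C@H](Cc2ccccc2)CO1 | starting material
13 | (4R)-4-benzyl-3-[3-methylidene-5-(triethylsilyloxy)pentanoyl]-1,3-oxazolidin-2-one | C=C(CCO[Si](CC)(CC)CC)CC(=O)N1[C@H](Cc2ccccc2)COC1=O | intermediate
14 | (4R)-4-benzyl-3-[(2R,3S,4R)-4-ethyl-3-hydroxy-2-[4-(triethylsilyloxy)but-1-en-2-yl]hept-6-enoyl]-1,3-oxazolidin-2-one | O=C1OC[C@@H](Cc2ccccc2)N1C(=O)[C@H](C(=C)CCO[Si](CC)(CC)CC)[C@@H](O)[C@H](CC)CC=C | intermediate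
15 | (2R,3S,4R)-4-ethyl-3-hydroxy-N-methoxy-N-methyl-2-[4-(triethylsilyloxy)but-1-en-2-yl]hept-6-enamide | CON(C)C(=O)[C@H](C(=C)CCO[Si](CC)(CC)CC)[C@@H](O)[C@H](CC)CC=C | intermediate
16 | (2R,3S,4R)-3-(tert-butyldimethylsilyloxy)-4-ethyl-N-methoxy-N-methyl-2-[4-(triethylsilyloxy)but-1-en-2-yl]hept-6-enamide | CON(C)C(=O)[C@H](C(=C)CCO[Si](CC)(CC)CC)[C@@H](O[Si](C)(C)C(C)(C)C)[C@H](CC)CC=C | intermediate
17 | (1R,5R,6S)-6-(tert-butyldimethylsilyloxy)-5-ethyl-N-methoxy-N-methyl-2-[2-(triethylsilyloxy)ethyl]cyclohex-2-ene-1-carboxamide | CC[C@@H]1CC=C(CCO[Si](CC)(CC)CC)[C@@H](C(=O)N(C)OC)[C@H]1O[Si](C)(C)C(C)(C)C | intermediate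
18 | epoxy Weinreb amide (C1–C9a epoxide of 17, anti to carboxamide and OTBS) | CC[C@@H]1C[C@@H]2O[C@]2(CCO[Si](CC)(CC)CC)[C@@H](C(=O)N(C)OC)[C@H]1O[Si](C)(C)C(C)(C)C | intermediate
19 | epoxy methyl ketone (acetyl on C12) | CC[C@@H]1C[C@@H]2O[C@]2(CCO[Si](CC)(CC)CC)[C@@H](C(C)=O)[C@H]1O[Si](C)(C)C(C)(C)C | intermediate
20 | 2,4,6-tri(propan-2-yl)benzenesulfonohydrazide | CC(C)c1cc(C(C)C)c(S(=O)(=O)NN)c(C(C)C)c1 | starting material
21 | (E)-2,4,6-tri(propan-2-yl)benzenesulfonylhydrazone of 19 | CC[C@@H]1C[C@@H]2O[C@]2(CCO[Si](CC)(CC)CC)[C@@H](/C(C)=N/NS(=O)(=O)c3c(C(C)C)cc(C(C)C)cc3C(C)C)[C@H]1O[Si](C)(C)C(C)(C)C | intermediate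
22 | C13 vinyllithium (epoxide intact) | CC[C@@H]1C[C@@H]2O[C@]2(CCO[Si](CC)(CC)CC)[C@@H](C(=C)[Li])[C@H]1O[Si](C)(C)C(C)(C)C | intermediate
23 | lithium 2-substituted acrylate (epoxide intact) | CC[C@@H]1C[C@@H]2O[C@]2(CCO[Si](CC)(CC)CC)[C@@H](C(=C)C(=O)[O-])[C@H]1O[Si](C)(C)C(C)(C)C.[Li+] | intermediate
24 | cis-fused α-methylene γ-lactone of ring C with C9a–OH (trans to O1), 2-hydroxyethyl on C1, C11–OTBS, C10 ethyl | CC[C@@H]1C[C@H](O)[C@@]2(CCO)OC(=O)C(=C)[C@H]2[C@H]1O[Si](C)(C)C(C)(C)C | intermediate
25 | keto aldehyde (C9a ketone, C3 aldehyde) of 24 | CC[C@@H]1CC(=O)[C@@]2(CC=O)OC(=O)C(=C)[C@H]2[C@H]1O[Si](C)(C)C(C)(C)C | intermediate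
26 | (R)-2-methylpropane-2-sulfinamide | CC(C)(C)[S@](N)=O | starting material
27 | (R)-N-tert-butanesulfinyl (E)-aldimine of 25 | CC[C@@H]1CC(=O)[C@@]2(C/C=N/[S@](=O)C(C)(C)C)OC(=O)C(=C)[C@H]2[C@H]1O[Si](C)(C)C(C)(C)C | intermediate
28 | 3-methylfuran-2(5H)-one | CC1=CCOC1=O | starting material
29 | triisopropyl[(3-methylfuran-2-yl)oxy]silane | Cc1ccoc1O[Si](C(C)C)(C(C)C)C(C)C | intermediate
30 | threo vinylogous Mannich adduct (C3 sulfinamide, C18 butenolide) | CC[C@@H]1CC(=O)[C@@]2(C[C@H](N[S@](=O)C(C)(C)C)[C@@H]3C=C(C)C(=O)O3)OC(=O)C(=C)[C@H]2[C@H]1O[Si](C)(C)C(C)(C)C | intermediate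
31 | hydrogenated bis-lactone keto sulfinamide | CC[C@@H]1CC(=O)[C@@]2(C[C@H](N[S@](=O)C(C)(C)C)[C@@H]3C[C@H](C)C(=O)O3)OC(=O)[C@@H](C)[C@H]2[C@H]1O[Si](C)(C)C(C)(C)C | intermediate
32 | C3 ammonium chloride of the aminoketone | CC[C@@H]1CC(=O)[C@@]2(C[C@H]([NH3+])[C@@H]3C[C@H](C)C(=O)O3)OC(=O)[C@@H](C)[C@H]2[C@H]1O[Si](C)(C)C(C)(C)C.[Cl-] | intermediate
33 | cyclic imine (N4=C9a, rings A, C, D, E in place, C11–OTBS) | CC[C@@H]1CC2=N[C@H]([C@@H]3C[C@H](C)C(=O)O3)C[C@@]24OC(=O)[C@@H](C)[C@H]4[C@H]1O[Si](C)(C)C(C)(C)C | intermediate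
34 | 1,4-diiodobutane | ICCCCI | starting material
35 | N-(4-iodobutyl) C9=C9a enamine | CC[C@@H]1C=C2N(CCCCI)[C@H]([C@@H]3C[C@H](C)C(=O)O3)C[C@@]24OC(=O)[C@@H](C)[C@H]4[C@H]1O[Si](C)(C)C(C)(C)C | intermediate
36 | 11-O-TBS ether of the target | CC[C@@H]1C2=C3N(CCCC2)[C@H]([C@@H]2C[C@H](C)C(=O)O2)C[C@@]32OC(=O)[C@@H](C)[C@H]2[C@H]1O[Si](C)(C)C(C)(C)C | intermediate
37 | target CNP0154902.1 | CC[C@@H]1C2=C3N(CCCC2)[C@H]([C@@H]2C[C@H](C)C(=O)O2)C[C@@]32OC(=O)[C@@H](C)[C@H]2[C@H]1O | target

**Step count and risks**

Total steps: 22. Longest linear sequence: 19 steps (steps 1–4, 7–16, 18–22).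

Steps most likely to fail:

1. Step 14. Risks: attack of the hydrazone aza-enolate or of the alkyllithium on the epoxide before carboxylation, base-induced opening of the β,γ-epoxide, or protonation of the vinyllithium before CO2 is added. Fallback: setting out from 19, kinetic enolisation on the methyl side with KN(SiMe3)2 and trapping with N-phenylbis(trifluoromethanesulfonimide) would give the enol triflate F1. Hydroxycarbonylation of F1 (Pd(OAc)2, dppf, CO 1 atm, KOAc, DMF–H2O, 60 °C) would give the epoxy acrylic acid F2 without any organolithium. Treating F2 with 1 M HCl in THF would close ring D and remove the triethylsilyl group, coming back to the route at 24.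

2. Step 18. Risks: poor facial or threo selectivity, β-elimination of the ring-D carboxylate from the enolisable sulfinimine, or conjugate addition of the silyloxyfuran to the α-methylene lactone. Fallback: setting out from 25, condensation with tert-butyl carbamate (camphorsulfonic acid cat., MeOH) would close ring A first, as the cyclic N-Boc methoxy aminal enecarbamate F3. Ionisation of F3 with BF3·OEt2 in the presence of 29 would give a cyclic N-acyliminium vinylogous Mannich reaction, a class with inherent threo selectivity whose facial selectivity here would rest on the quaternary centre C1, leading to the butenolide F4. Hydrogenation of both lactone alkenes (H2, Rh/Al2O3) would give F5, and CF3CO2H would remove the Boc group, coming back to the route at 33.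

3. Step 21. Risks: slow N-alkylation of the hindered ketimine, intermolecular over-alkylation, or failure of the seven-membered ring closure. Fallback: setting out from 33, the order of bond formation is reversed. Deprotonation at C9 with LiN(iPr)2 (1.0 equiv, THF, −78 °C) and C-alkylation of the lithiated imine with 1-chloro-4-iodobutane would give the C9-(4-chlorobutyl) imine F6 as a mixture of C9 epimers. Heating F6 with NaI and K2CO3 in MeCN (70 °C) would then close ring B by 7-exo-tet N-alkylation and deprotonation, coming back to the route at 36.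

**Further compounds**

F1 | step 14 | enol triflate of 19 (CH2=C(OTf) on C12, epoxide intact) | CC[C@@H]1C[C@@H]2O[C@]2(CCO[Si](CC)(CC)CC)[C@@H](C(=C)OS(=O)(=O)C(F)(F)F)[C@H]1O[Si](C)(C)C(C)(C)C
F2 | step 14 | epoxy acrylic acid (free acid of 23) | CC[C@@H]1C[C@@H]2O[C@]2(CCO[Si](CC)(CC)CC)[C@@H](C(=C)C(O)=O)[C@H]1O[Si](C)(C)C(C)(C)C
F3 | step 18 | cyclic N-Boc C3-methoxy aminal enecarbamate (ring A closed, C9=C9a; C3 epimers) | CC[C@@H]1C=C2N(C(=O)OC(C)(C)C)C(OC)C[C@@]23OC(=O)C(=C)[C@H]3[C@H]1O[Si](C)(C)C(C)(C)C
F4 | step 18 | N-Boc threo butenolide adduct | CC[C@@H]1C=C2N(C(=O)OC(C)(C)C)[C@H]([C@@H]4C=C(C)C(=O)O4)C[C@@]23OC(=O)C(=C)[C@H]3[C@H]1O[Si](C)(C)C(C)(C)C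
F5 | step 18 | N-Boc enecarbamate with both lactones saturated | CC[C@@H]1C=C2N(C(=O)OC(C)(C)C)[C@H]([C@@H]4C[C@H](C)C(=O)O4)C[C@@]23OC(=O)[C@@H](C)[C@H]3[C@H]1O[Si](C)(C)C(C)(C)C
F6 | step 21 | C9-(4-chlorobutyl) cyclic imine (C9 epimers) | CC[C@@H]1C(CCCCCl)C2=N[C@H]([C@@H]3C[C@H](C)C(=O)O3)C[C@@]24OC(=O)[C@@H](C)[C@H]4[C@H]1O[Si](C)(C)C(C)(C)C
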